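**Plan**
- Retrosynthesis: cut the C5–vinyl bond (Heck, acrolein diethyl acetal), return CH2OH to an ester and trans to cis, then cut the C2–C3 bond of the dihydrofuran ring, then the aryl–C(diazo) bond and the ArO–CH2 ether bond.
- Forward: ortho-iodination of 4-bromo-2-methoxyphenol, O-benzylation, palladium-catalysed arylation of ethyl diazoacetate at C–I, then ring B (the dihydrofuran) is closed on the preformed arene ring A by carbene C–H insertion; C3 epimerisation, ester reduction and Heck chain extension follow.
- Enabling feature: C2 is a benzylic OCH2 carbon flanked by ring oxygen O1 and the electron-rich 3,4-dimethoxyphenyl ring, and its hydridic C–H bonds lie 1,5 to C3, so a carbene at C3 reaches them through a five-membered transition state.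
- Helpers: the diazo group (lost as N2), the ester oxidation level at the C3 substituent (reduced later), and bromine at C5 as placeholder for the enal chain.
- Stereochemistry: C2 (R) from the chiral dirhodium catalyst choosing one enantiotopic benzylic hydrogen; C3 first cis (kinetic), then equilibrated to trans with C2 as fixed reference; E-alkene from the Heck reaction.

Key step: step 4

Assumption: Rh2(S-PTTL)4 is taken to select the benzylic hydrogen that leads to the (2R) configuration, by analogy with the closest 2-(benzyloxy)aryl diazoacetate cases; if the sense proved opposite, Rh2(R-PTTL)4 would be used with no other change.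

Step 1
Reactants: 1 4-bromo-2-methoxyphenol
Product: 2 4-bromo-2-iodo-6-methoxyphenol
Conditions: NIS (1.05 equiv), TsOH·H2O (10 mol %), MeCN, 0 °C to rt
Reagents that add atoms: N-iodosuccinimide, O=C1CCC(=O)N1I
Why: Electrophilic aromatic iodination; the hydroxyl group is the strongest director, its para position is blocked by bromine and C6 is its only free ortho position, so iodine should enter there.

Step 2
Reactants: 2 4-bromo-2-iodo-6-methoxyphenol; 3 3,4-dimethoxybenzyl chloride
Product: 4 5-bromo-2-[(3,4-dimethoxyphenyl)methoxy]-1-iodo-3-methoxybenzene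
Conditions: K2CO3 (2 equiv), KI (10 mol %), DMF, 60 °C
Reagents that add atoms: none
Why: Williamson ether synthesis; the phenoxide should displace the reactive benzylic chloride by SN2 (iodide catalysis) despite the two ortho substituents.

Step 3
Reactants: 4 5-bromo-2-[(3,4-dimethoxyphenyl)methoxy]-1-iodo-3-methoxybenzene; 5 ethyl diazoacetate
Product: 6 ethyl 2-{5-bromo-2-[(3,4-dimethoxyphenyl)methoxy]-3-methoxyphenyl}-2-diazoacetate
Conditions: Pd(PPh3)4 (5 mol %), Ag2CO3 (0.5 equiv), Et3N (1.3 equiv), toluene, rt, dark
Reagents that add atoms: none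
Why: Palladium-catalysed cross-coupling of an aryl iodide with the C–H bond of a diazoacetate with retention of the diazo group; zerovalent palladium inserts into C–I much faster than into C–Br at rt, so the bromide should survive.

Step 4
Reactants: 6 ethyl 2-{5-bromo-2-[(3,4-dimethoxyphenyl)methoxy]-3-methoxyphenyl}-2-diazoacetate
Product: 7 ethyl (2R,3S)-5-bromo-2-(3,4-dimethoxyphenyl)-7-methoxy-2,3-dihydro-1-benzofuran-3-carboxylate (cis)
Conditions: Rh2(S-PTTL)4 (dirhodium tetrakis[N-phthaloyl-(S)-tert-leucinate], 1 mol %), toluene, −78 °C to −60 °C, slow addition of 6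
Reagents that add atoms: none
Why: The divalent rhodium carboxylate dimer expels N2 from 6 to give an electrophilic donor/acceptor rhodium carbene at the future C3, which inserts through a concerted, hydride-transfer-like three-centre transition state into one benzylic O–CH2 hydrogen of the 3,4-dimethoxybenzyl ether, forming the C2–C3 bond and releasing the catalyst. The closest known reaction type is the enantioselective intramolecular 1,5 C–H insertion of 2-(benzyloxy)aryl diazoacetates to cis-2-aryl-2,3-dihydrobenzofuran-3-carboxylates under chiral dirhodium tetracarboxylate catalysis. Ring B, the five-membered dihydrofuran, is closed by 1,5-insertion onto the existing arene ring A, which is the normal mode for carbene C–H insertion. C2 (R) is set by the catalyst, whose phthalimide-walled pocket should let only one of the two enantiotopic benzylic hydrogens reach the carbene; C3 (S, cis to the aryl group) should follow from the kinetic preference of the compact transition state and is corrected in step 5. The step needs site selectivity for the benzylic ether C–H over cyclopropanation or Büchner attack on the dimethoxyphenyl ring, over the ester ethyl C–H bonds and over carbene dimerisation. The substrate secures this because its only activated C–H bonds (alpha to oxygen and benzylic to an electron-rich ring) lie exactly 1,5 to the carbene carbon, the ester ethyl group is unactivated and held away in the Z-ester conformation, slow addition at low temperature keeps the diazo concentration low, and the aryl bromide and methoxy groups are inert to the carbene.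

Step 5
Reactants: 7 ethyl (2R,3S)-5-bromo-2-(3,4-dimethoxyphenyl)-7-methoxy-2,3-dihydro-1-benzofuran-3-carboxylate (cis)
Product: 8 ethyl (2R,3R)-5-bromo-2-(3,4-dimethoxyphenyl)-7-methoxy-2,3-dihydro-1-benzofuran-3-carboxylate (trans)
Conditions: NaOEt (0.3 equiv), EtOH, 0 °C to rt
Reagents that add atoms: none
Why: Base-mediated epimerisation through the C3 ester enolate should converge on the thermodynamically favoured trans isomer, while C2 carries no acidic hydrogen and stays fixed; ethoxide matches the ester so no transesterification mixture arises.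

Step 6
Reactants: 8 ethyl (2R,3R)-5-bromo-2-(3,4-dimethoxyphenyl)-7-methoxy-2,3-dihydro-1-benzofuran-3-carboxylate (trans)
Product: 9 [(2R,3S)-5-bromo-2-(3,4-dimethoxyphenyl)-7-methoxy-2,3-dihydro-1-benzofuran-3-yl]methanol
Conditions: LiBH4 (2 equiv), THF, 0 °C to rt; aq NH4Cl work-up
Reagents that add atoms: none
Why: Chemoselective hydride reduction of the ester to the primary alcohol; the aryl bromide and the benzylic ether should be inert to LiBH4 and no stereocentre is touched (the 3S descriptor reflects only the changed priority of the substituent).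

Step 7
Reactants: 9 [(2R,3S)-5-bromo-2-(3,4-dimethoxyphenyl)-7-methoxy-2,3-dihydro-1-benzofuran-3-yl]methanol; 10 acrolein diethyl acetal
Product: 12 4-O-methylbalanophonin, via enal diethyl acetal 11 (not isolated)
Conditions: Pd(OAc)2 (3 mol %), nBu4NOAc (2 equiv), K2CO3 (1.5 equiv), KCl (1 equiv), DMF, 90 °C; then 2 M HCl, rt
Reagents that add atoms: water, O
Why: Mizoroki–Heck reaction of the aryl bromide with the terminal alkene; syn-insertion and syn β-hydride elimination of the benzylic hydrogen (favoured over the acetal hydrogen in the acetate/carbonate medium) should give the E-cinnamyl acetal, and mild acid hydrolysis should unveil the E-enal without affecting C2 or C3.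

**Compound list**
1 | 4-bromo-2-methoxyphenol | COc1cc(Br)ccc1O | starting material
2 | 4-bromo-2-iodo-6-methoxyphenol | COc1cc(Br)cc(I)c1O | intermediate
3 | 3,4-dimethoxybenzyl chloride (4-(chloromethyl)-1,2-dimethoxybenzene) | COc1ccc(CCl)cc1OC | starting material
4 | 5-bromo-2-[(3,4-dimethoxyphenyl)methoxy]-1-iodo-3-methoxybenzene | COc1cc(Br)cc(I)c1OCc1ccc(OC)c(OC)c1 | intermediate
5 | ethyl diazoacetate | CCOC(=O)C=[N+]=[N-] | starting material
6 | ethyl 2-{5-bromo-2-[(3,4-dimethoxyphenyl)methoxy]-3-methoxyphenyl}-2-diazoacetate | CCOC(=O)C(=[N+]=[N-])c1cc(Br)cc(OC)c1OCc1ccc(OC)c(OC)c1 | intermediate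
7 | ethyl (2R,3S)-5-bromo-2-(3,4-dimethoxyphenyl)-7-methoxy-2,3-dihydro-1-benzofuran-3-carboxylate (cis) | COc1ccc([C@@H]2Oc3c(OC)cc(Br)cc3[C@@H]2C(=O)OCC)cc1OC | intermediate
8 | ethyl (2R,3R)-5-bromo-2-(3,4-dimethoxyphenyl)-7-methoxy-2,3-dihydro-1-benzofuran-3-carboxylate (trans) | COc1ccc([C@@H]2Oc3c(OC)cc(Br)cc3[C@H]2C(=O)OCC)cc1OC | intermediate
9 | [(2R,3S)-5-bromo-2-(3,4-dimethoxyphenyl)-7-methoxy-2,3-dihydro-1-benzofuran-3-yl]methanol | COc1ccc([C@@H]2Oc3c(OC)cc(Br)cc3[C@H]2CO)cc1OC | intermediate
10 | acrolein diethyl acetal (3,3-diethoxyprop-1-ene) | C=CC(OCC)OCC | starting material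
11 | [(2R,3S)-5-[(E)-3,3-diethoxyprop-1-enyl]-2-(3,4-dimethoxyphenyl)-7-methoxy-2,3-dihydro-1-benzofuran-3-yl]methanol | COc1ccc([C@@H]2Oc3c(OC)cc(/C=C/C(OCC)OCC)cc3[C@H]2CO)cc1OC | intermediate
12 | 4-O-methylbalanophonin, (E)-3-[(2R,3S)-2-(3,4-dimethoxyphenyl)-3-(hydroxymethyl)-7-methoxy-2,3-dihydro-1-benzofuran-5-yl]prop-2-enal | COc1ccc([C@@H]2Oc3c(OC)cc(/C=C/C=O)cc3[C@H]2CO)cc1OC | target

Total step count: 7. Longest linear sequence: 7 steps (1 to 12).

**Steps most likely to fail**

Step 4. The risk is poor discrimination between the two enantiotopic benzylic hydrogens (low enantioselectivity), because the methoxy group flanking the benzyloxy tether twists it differently from simpler substrates and the ester is ethyl. Fallback: from 6, decomposition with the achiral catalyst Rh2(OAc)4 in CH2Cl2 at rt should give the cis/trans mixture without enantiocontrol, ethyl 5-bromo-2-(3,4-dimethoxyphenyl)-7-methoxy-2,3-dihydro-1-benzofuran-3-carboxylate F1. NaOEt in EtOH should converge it on the racemic trans ester F2. Preparative chromatography on a chiral stationary phase (amylose tris(3,5-dimethylphenylcarbamate), supercritical CO2/MeOH) should then separate the (2R,3R) ester from its (2S,3S) enantiomer F3, and the route is rejoined at 8. Absolute configuration then comes from resolution instead of catalyst control.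

Step 3. The risk is slow coupling at the ortho-alkoxy-hindered iodide, so that palladium-induced decomposition of ethyl diazoacetate (carbene dimerisation) outruns arylation. Fallback: from 4, copper-catalysed arylation of diethyl malonate at the C–I bond (CuI, 2-picolinic acid, Cs2CO3, dioxane, rt to 70 °C) should give the aryl malonate diethyl 2-{5-bromo-2-[(3,4-dimethoxyphenyl)methoxy]-3-methoxyphenyl}propanedioate F4. Krapcho dealkoxycarbonylation (LiCl, wet DMSO, 140 °C) should give the arylacetate ethyl 2-{5-bromo-2-[(3,4-dimethoxyphenyl)methoxy]-3-methoxyphenyl}acetate F5. Regitz diazo transfer (4-acetamidobenzenesulfonyl azide, DBU, MeCN, 0 °C to rt) returns to 6.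

Step 7. The risk is slow oxidative addition into the electron-rich C–Br bond, which would allow β-hydride elimination toward the acetal carbon (giving a saturated ester after hydrolysis) or palladium-mediated oxidation of the free primary alcohol. Fallback: from 9, n-BuLi (2.2 equiv; the first equivalent forms the alkoxide) in THF at −78 °C followed by DMF should give the aldehyde (2R,3S)-2-(3,4-dimethoxyphenyl)-3-(hydroxymethyl)-7-methoxy-2,3-dihydro-1-benzofuran-5-carbaldehyde F6. Wittig olefination with (triphenylphosphoranylidene)acetaldehyde (1.1 equiv, toluene, 80 °C) should extend it E-selectively by two carbons and arrive at 12.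

**Further compounds**
F1 | step 4 | ethyl 5-bromo-2-(3,4-dimethoxyphenyl)-7-methoxy-2,3-dihydro-1-benzofuran-3-carboxylate (cis/trans mixture, no enantiocontrol) | CCOC(=O)C1c2cc(Br)cc(OC)c2OC1c1ccc(OC)c(OC)c1
F2 | step 4 | racemic trans ester, ethyl (2R,3R)- and (2S,3S)-5-bromo-2-(3,4-dimethoxyphenyl)-7-methoxy-2,3-dihydro-1-benzofuran-3-carboxylate | COc1ccc([C@@H]2Oc3c(OC)cc(Br)cc3[C@H]2C(=O)OCC)cc1OC.COc1ccc([C@H]2Oc3c(OC)cc(Br)cc3[C@@H]2C(=O)OCC)cc1OC
F3 | step 4 | ethyl (2S,3S)-5-bromo-2-(3,4-dimethoxyphenyl)-7-methoxy-2,3-dihydro-1-benzofuran-3-carboxylate | COc1ccc([C@H]2Oc3c(OC)cc(Br)cc3[C@@H]2C(=O)OCC)cc1OC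
F4 | step 3 | diethyl 2-{5-bromo-2-[(3,4-dimethoxyphenyl)methoxy]-3-methoxyphenyl}propanedioate | CCOC(=O)C(C(=O)OCC)c1cc(Br)cc(OC)c1OCc1ccc(OC)c(OC)c1
F5 | step 3 | ethyl 2-{5-bromo-2-[(3,4-dimethoxyphenyl)methoxy]-3-methoxyphenyl}acetate | CCOC(=O)Cc1cc(Br)cc(OC)c1OCc1ccc(OC)c(OC)c1
F6 | step 7 | (2R,3S)-2-(3,4-dimethoxyphenyl)-3-(hydroxymethyl)-7-methoxy-2,3-dihydro-1-benzofuran-5-carbaldehyde | COc1ccc([C@@H]2Oc3c(OC)cc(C=O)cc3[C@H]2CO)cc1OC
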